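The route is disconnected at the Z C1'=C2' double bond of the C8 side chain (C1'–C4', counted from ring A). This alkene lies between two oxygens, the C7 phenol oxygen of ring A and the C3' tertiary hydroxyl, so one silicon atom can bridge them. In the resulting diene, an (S)-7-silyloxy-8-vinylflavanone tied through O7–Si–O3' to the (R)-vinyl carbinol acetate, ring-closing metathesis joins the two vinyl groups, closes an eight-membered ring and so allows only the cis alkene; fluoride then removes silicon. The tether is diphenylsilylene, not dimethylsilylene, because an aryloxy(alkoxy)dimethylsilane would not survive isolation; the skeleton is otherwise unchanged.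

Key step: step 8

Assumption: the ligand enantiomers written in steps 1 and 5 are those expected from the usual facial models to give (R)-3 and (2S)-10; each configuration is to be confirmed on first running (optical rotation of 3, circular dichroism of 10), and the antipodal ligand is used if the sense is reversed.

Step 1
Reactants: 1 isoprene monoepoxide (racemic 2-methyl-2-vinyloxirane)
Product: 3 (R)-2-methylbut-3-ene-1,2-diol, via monoalkyl carbonate salt 2 (not isolated)
Conditions: Pd2(dba)3·CHCl3 (1 mol %), (S,S)-DACH-phenyl ligand [(1S,2S)-N,N'-bis(2-diphenylphosphinobenzoyl)cyclohexane-1,2-diamine] (3 mol %), Et3B (1 mol %), NaHCO3, H2O/CH2Cl2, rt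
Reagents that add atoms: sodium hydrogen carbonate, [Na+].OC(=O)[O-]
Why: Palladium-catalysed dynamic kinetic asymmetric allylic substitution, in which zerovalent palladium opens both enantiomers of 1 to π-allyl complexes that interconvert faster than they are trapped, boron-bound hydrogen carbonate is delivered to the substituted allyl terminus inside the chiral ligand pocket to set the tertiary centre as (R), and carbonate 2 is hydrolysed in the aqueous phase.

Step 2
Reactants: 3 (R)-2-methylbut-3-ene-1,2-diol
Product: 4 (R)-2-hydroxy-2-methylbut-3-en-1-yl acetate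
Conditions: Ac2O (1.05 equiv), pyridine, CH2Cl2, 0 °C
Reagents that add atoms: acetic anhydride, CC(=O)OC(C)=O
Why: Kinetically selective O-acetylation, since the primary hydroxyl is acylated far faster than the tertiary allylic one at 0 °C without a nucleophilic catalyst, and the stereocentre is not involved.

Step 3
Reactants: 5 2-bromoresorcinol
Product: 6 1-(3-bromo-2,4-dihydroxyphenyl)ethan-1-one
Conditions: AcOH, BF3·OEt2, 90 °C; then H2O
Reagents that add atoms: acetic acid, CC(=O)O
Why: Friedel–Crafts (Nencki-type) C-acylation, in which the only positions activated ortho/para by both hydroxyls are the equivalent C4 and C6, so a single chelated ortho-hydroxyacetophenone should form.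

Step 4
Reactants: 6 1-(3-bromo-2,4-dihydroxyphenyl)ethan-1-one
Product: 8 8-bromo-7-hydroxy-4H-chromen-4-one, via enaminone 7 (not isolated)
Conditions: Me2NCH(OMe)2 (2.5 equiv), toluene, 80 °C; then conc. HCl, CH2Cl2, 40 °C
Reagents that add atoms: N,N-dimethylformamide dimethyl acetal, COC(OC)N(C)C
Why: Enaminone route to chromones, in which the acetyl methyl group condenses with the formamide acetal to give 7 and acid then triggers conjugate addition of the chelated 2-hydroxyl with loss of dimethylamine, leaving the former 4-hydroxyl as the 7-hydroxyl and bromine at C8.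

Step 5
Reactants: 8 8-bromo-7-hydroxy-4H-chromen-4-one; 9 phenylboronic acid
Product: 10 (S)-8-bromo-7-hydroxy-2-phenylchroman-4-one
Conditions: 9 (2 equiv), Pd(OCOCF3)2 (5 mol %), (R)-t-BuPyOx [(R)-4-tert-butyl-2-(pyridin-2-yl)-4,5-dihydrooxazole] (6 mol %), NH4PF6 (30 mol %), H2O (5 equiv), ClCH2CH2Cl, 60 °C
Reagents that add atoms: none
Why: Palladium-catalysed asymmetric conjugate addition of an arylboronic acid to a chromone, in which transmetalation gives a cationic aryl complex of divalent palladium that inserts the C2=C3 bond on the face chosen by the tert-butyloxazoline ligand to set C2 as (S) before the palladium enolate is protonated by water, and because no zerovalent palladium takes part the C–Br bond and the free phenol should be tolerated.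

Step 6
Reactants: 10 (S)-8-bromo-7-hydroxy-2-phenylchroman-4-one
Product: 11 (S)-7-hydroxy-2-phenyl-8-vinylchroman-4-one
Conditions: CH2=CHSnBu3 (1.5 equiv), Pd(PPh3)4 (5 mol %), BHT (cat.), toluene, 100 °C
Reagents that add atoms: tributyl(vinyl)stannane, C=C[Sn](CCCC)(CCCC)CCCC
Why: Stille coupling under neutral conditions, in which oxidative addition of the C8–Br bond to zerovalent palladium, vinyl transfer from tin and reductive elimination install the 8-vinyl group without base, so the C2 stereocentre, which is prone to retro-oxa-Michael ring opening, is not endangered.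

Step 7
Reactants: 4 (R)-2-hydroxy-2-methylbut-3-en-1-yl acetate; 12 dichlorodiphenylsilane; 11 (S)-7-hydroxy-2-phenyl-8-vinylchroman-4-one
Product: 14 (R)-2-methyl-2-[({[(S)-4-oxo-2-phenyl-8-vinylchroman-7-yl]oxy}diphenylsilyl)oxy]but-3-en-1-yl acetate (diphenylsilylene-tethered diene), via chlorosilane 13 (not isolated)
Conditions: 4 (1.3 equiv), 12 (1.2 equiv), Et3N, DMAP (cat.), CH2Cl2, 0 °C to rt; then 11 (1.0 equiv), Et3N, rt
Reagents that add atoms: none
Why: Stepwise nucleophilic substitution at silicon (silyl ether formation), in which the hindered tertiary hydroxyl displaces one chloride and stops there, as in the preparation of tert-butoxydiphenylsilyl chloride, and the acidic phenol then displaces the second chloride to give the unsymmetrical silylene acetal with both stereocentres untouched.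

Step 8
Reactants: 14 diphenylsilylene-tethered diene
Product: 15 eight-membered cyclic diphenylsilylene acetal bridging O7 of the (2S)-flavanone and O3' of the (R)-configured side chain and containing the Z C1'=C2' alkene
Conditions: second-generation Hoveyda–Grubbs catalyst (H2IMes)Cl2Ru(=CH-C6H4-2-OiPr) (10 mol %, in portions), toluene (2 mM), 80 °C, Ar sparge
Reagents that add atoms: none
Why: The ruthenium alkylidene exchanges with one of the two vinyl groups (most likely the C8 styrenyl one) to give a substrate-bound alkylidene, which adds across the other vinyl group in an intramolecular [2+2] cycloaddition and cycloreverts, forming the C1'=C2' bond and releasing ethylene into the argon stream. The closest known reaction type is temporary silicon-tethered ring-closing metathesis of bis(alkoxy)silanes, here with one aryloxy arm. The ring closes as an eight-membered 1,3-dioxa-2-silacyclooctene (O7, Si, O3', C3', C2', C1', C8, C7) by alkene–alkene metathesis at its C1'–C2' edge, helped by three rigid elements: the cis C7–C8 arene bond, the diphenyl-substituted silicon and the quaternary C3'. The only new stereo-element is the alkene geometry, which the ring fixes as Z because a benzo-fused eight-membered ring cannot span a trans double bond; C2 and C3' are spectators. The step needs cyclisation to outrun oligomerisation and needs no olefin migration: high dilution and the intramolecular setting should secure the first, and the absence of allylic hydrogens on either vinyl group (aryl carbon and quaternary C3') excludes the second.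

Step 9
Reactants: 15 eight-membered cyclic diphenylsilylene acetal
Product: 16 [(2R,3Z)-2-hydroxy-4-[(2S)-7-hydroxy-4-oxo-2-phenylchroman-8-yl]-2-methylbut-3-en-1-yl] acetate (target, CNP0372308.1)
Conditions: Bu4NF/AcOH (1:1, 3 equiv), THF, 0 °C; neutral work-up
Reagents that add atoms: none
Why: Fluoride-induced cleavage of silyl ethers, in which fluoride attacks silicon and expels first the aryloxide and then the tertiary alkoxide while the acetic acid buffer keeps the medium near neutral, so that the acetate, the C2 stereocentre and the cis-disposed phenol and tertiary allylic alcohol (which acid could dehydrate to a 2H-chromene) should be left alone.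

Compound list
1 | isoprene monoepoxide (racemic 2-methyl-2-vinyloxirane) | CC1(C=C)CO1 | starting material
2 | sodium (R)-1-hydroxy-2-methylbut-3-en-2-yl carbonate | OC[C@](C)(OC(=O)[O-])C=C.[Na+] | intermediate
3 | (R)-2-methylbut-3-ene-1,2-diol | OC[C@](C)(O)C=C | intermediate
4 | (R)-2-hydroxy-2-methylbut-3-en-1-yl acetate | CC(=O)OC[C@](C)(O)C=C | intermediate
5 | 2-bromoresorcinol | Oc1cccc(O)c1Br | starting material
6 | 1-(3-bromo-2,4-dihydroxyphenyl)ethan-1-one | CC(=O)c1ccc(O)c(Br)c1O | intermediate
7 | (E)-1-(3-bromo-2,4-dihydroxyphenyl)-3-(dimethylamino)prop-2-en-1-one | CN(C)/C=C/C(=O)c1ccc(O)c(Br)c1O | intermediate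
8 | 8-bromo-7-hydroxy-4H-chromen-4-one | O=c1ccoc2c(Br)c(O)ccc12 | intermediate
9 | phenylboronic acid | OB(O)c1ccccc1 | starting material
10 | (S)-8-bromo-7-hydroxy-2-phenylchroman-4-one | Oc1ccc2c(c1Br)O[C@H](c1ccccc1)CC2=O | intermediate
11 | (S)-7-hydroxy-2-phenyl-8-vinylchroman-4-one | Oc1ccc2c(c1C=C)O[C@H](c1ccccc1)CC2=O | intermediate
12 | dichlorodiphenylsilane | Cl[Si](Cl)(c1ccccc1)c1ccccc1 | starting material
13 | (R)-2-[(chlorodiphenylsilyl)oxy]-2-methylbut-3-en-1-yl acetate | CC(=O)OC[C@](C)(O[Si](Cl)(c1ccccc1)c1ccccc1)C=C | intermediate
14 | (R)-2-methyl-2-[({[(S)-4-oxo-2-phenyl-8-vinylchroman-7-yl]oxy}diphenylsilyl)oxy]but-3-en-1-yl acetate | CC(=O)OC[C@](C)(O[Si](c1ccccc1)(c1ccccc1)Oc1ccc2c(c1C=C)O[C@H](c1ccccc1)CC2=O)C=C | intermediate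
15 | eight-membered cyclic diphenylsilylene acetal (O7–SiPh2–O3') with Z C1'=C2', (2S), (3'R) | CC(=O)OC[C@@]1(C)/C=C\c2c(ccc3c2O[C@H](c2ccccc2)CC3=O)O[Si](c2ccccc2)(c2ccccc2)O1 | intermediate
16 | [(2R,3Z)-2-hydroxy-4-[(2S)-7-hydroxy-4-oxo-2-phenylchroman-8-yl]-2-methylbut-3-en-1-yl] acetate | CC(=O)OC[C@](C)(O)/C=C\c1c(O)ccc2c1O[C@H](c1ccccc1)CC2=O | target

Total step count: 9, with no protecting groups; the silicon tether is the only temporary group.
Longest linear sequence: 7 steps (steps 3 to 9, from 2-bromoresorcinol); the carbinol acetate 4 is made in a 2-step side branch.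

Steps most likely to fail

1. Step 8. The two hindered vinyl groups may fail to engage, the ruthenium alkylidene formed at C8 may rest as an O1-chelate and turn over slowly, or intermolecular metathesis may outrun closure of the medium ring. The fallback makes the alkene trans first and then inverts it. It sets out from bromide 10 and carbinol acetate 4: a Mizoroki–Heck coupling (Pd[P(t-Bu)3]2, Cy2NMe, dioxane, 80 °C) should give the E isomer of the target, (R,E)-2-hydroxy-4-[(S)-7-hydroxy-4-oxo-2-phenylchroman-8-yl]-2-methylbut-3-en-1-yl acetate F1, since the quaternary C3' carries no hydrogen and β-hydride elimination can occur only toward the benzylic carbon. Triplet-sensitised E-to-Z photoisomerisation (fac-Ir(ppy)3, 450 nm light, MeCN, rt) should then enrich the cis alkene, because the cis isomer is twisted out of conjugation by the quaternary C3' against the di-ortho-substituted ring and no longer accepts energy from the sensitiser. The fallback rejoins the route at target 16.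

2. Step 5. The acidic ortho-bromophenol may bind the cationic palladium catalyst and stall turnover, or facial discrimination may be insufficient with the 8-substituent present. The fallback masks the phenol and changes the metal. From chromone 8, MOMCl/iPr2NEt (CH2Cl2, 0 °C) should give 8-bromo-7-(methoxymethoxy)-4H-chromen-4-one F2. Rhodium-catalysed asymmetric 1,4-addition of 9 ([Rh(OH)(cod)]2 with an electron-poor MeO-BIPHEP-type bisphosphine carrying 3,4,5-trifluorophenyl groups on phosphorus, aqueous toluene, no added base) should then give (S)-8-bromo-7-(methoxymethoxy)-2-phenylchroman-4-one F3. Methanolic HCl at 40 °C, applied before any vinyl group is present, removes the acetal and returns to 10.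

3. Step 7. Substitution at silicon may scramble to the symmetrical bis(alkoxy)- and bis(aryloxy)silanes, or the aryloxy–silicon bond may hydrolyse during isolation. The fallback builds a bulkier diisopropylsilylene tether by a hydrosilane route that cannot give symmetrical products. From 4, iPr2Si(H)Cl/imidazole (CH2Cl2, 0 °C to rt) should give (R)-2-[(diisopropylsilyl)oxy]-2-methylbut-3-en-1-yl acetate F4. N-Bromosuccinimide (slightly less than one equivalent, 0 °C) converts Si–H into Si–Br, giving (R)-2-{[bromo(diisopropyl)silyl]oxy}-2-methylbut-3-en-1-yl acetate F5, which is not isolated. Addition of phenol 11 with imidazole should give the diisopropylsilylene-tethered diene F6. The same ring-closing metathesis as in step 8 should give the eight-membered cyclic diisopropylsilylene acetal F7, and Bu4NF/AcOH cleavage as in step 9 returns to target 16.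

Further compounds
F1 | step 8 | (R,E)-2-hydroxy-4-[(S)-7-hydroxy-4-oxo-2-phenylchroman-8-yl]-2-methylbut-3-en-1-yl acetate | CC(=O)OC[C@](C)(O)/C=C/c1c(O)ccc2c1O[C@H](c1ccccc1)CC2=O
F2 | step 5 | 8-bromo-7-(methoxymethoxy)-4H-chromen-4-one | COCOc1ccc2c(c1Br)occc2=O
F3 | step 5 | (S)-8-bromo-7-(methoxymethoxy)-2-phenylchroman-4-one | COCOc1ccc2c(c1Br)O[C@H](c1ccccc1)CC2=O
F4 | step 7 | (R)-2-[(diisopropylsilyl)oxy]-2-methylbut-3-en-1-yl acetate | CC(=O)OC[C@](C)(O[SiH](C(C)C)C(C)C)C=C
F5 | step 7 | (R)-2-{[bromo(diisopropyl)silyl]oxy}-2-methylbut-3-en-1-yl acetate | CC(=O)OC[C@](C)(O[Si](Br)(C(C)C)C(C)C)C=C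
F6 | step 7 | (R)-2-methyl-2-[({[(S)-4-oxo-2-phenyl-8-vinylchroman-7-yl]oxy}diisopropylsilyl)oxy]but-3-en-1-yl acetate | CC(=O)OC[C@](C)(O[Si](C(C)C)(C(C)C)Oc1ccc2c(c1C=C)O[C@H](c1ccccc1)CC2=O)C=C
F7 | step 7 | eight-membered cyclic diisopropylsilylene acetal (O7–Si(iPr)2–O3') with Z C1'=C2', (2S), (3'R) | CC(=O)OC[C@@]1(C)/C=C\c2c(ccc3c2O[C@H](c2ccccc2)CC3=O)O[Si](C(C)C)(C(C)C)O1
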